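**Strategy**

Ring C (the pyran ring; flavan numbering) is disconnected at C2–C3. C2 carries the ring oxygen O1 and the electron-rich catechol ring B, so its C–H bond is hydridic; C3 lies next to C4, which as a ketone makes C3 enolisable. The precursor is therefore an open benzyl aryl ether: a phloroacetophenone (ring A) whose O1 bears the ring-B benzyl group and whose C3 already bears the protected gallate. Hydride abstraction at C2 by DDQ under a chiral phosphoric acid gives an oxocarbenium ion that the C3 enol attacks, closing ring C and setting C2 and C3 (trans) in one operation. Reduction with LiBH(s-Bu)3 then sets C4 cis to the gallate, and hydrogenolysis frees the phenols.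

Key step: step 5

Assumption: the sense of induction of the chiral acid in step 5 cannot be predicted with certainty; the acid enantiomer that gives the (2R) product is chosen by trial.

**Route**

Step 1
Reactants: 1 2',4',6'-trihydroxyacetophenone
Product: 2 1-[2,4-bis(benzyloxy)-6-hydroxyphenyl]ethan-1-one
Conditions: BnBr (2.1 equiv), K2CO3, DMF, rt
Reagents that add atoms: benzyl bromide, BrCc1ccccc1
Why: Williamson etherification; the hydroxyl that is hydrogen-bonded to the acetyl carbonyl is the least nucleophilic, so two equivalents of halide should leave it free.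

Step 2
Reactants: 2 1-[2,4-bis(benzyloxy)-6-hydroxyphenyl]ethan-1-one; 3 3,4-bis(benzyloxy)benzyl chloride
Product: 4 1-[2,4-bis(benzyloxy)-6-{[3,4-bis(benzyloxy)phenyl]methoxy}phenyl]ethan-1-one
Conditions: K2CO3, n-Bu4NI (cat.), DMF, 70 °C
Reagents that add atoms: none
Why: Williamson etherification with Finkelstein activation; heating should force alkylation of the chelated phenol and installs the O1–CH2–aryl unit whose methylene becomes C2.

Step 3
Reactants: 4 1-[2,4-bis(benzyloxy)-6-{[3,4-bis(benzyloxy)phenyl]methoxy}phenyl]ethan-1-one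
Product: 6 1-[2,4-bis(benzyloxy)-6-{[3,4-bis(benzyloxy)phenyl]methoxy}phenyl]-2-bromoethan-1-one, via trimethylsilyl enol ether 5 (not isolated)
Conditions: TMSOTf, Et3N, CH2Cl2, 0 °C; then crude 5, NBS, THF, −78 °C
Reagents that add atoms: trimethylsilyl trifluoromethanesulfonate, C[Si](C)(C)OS(=O)(=O)C(F)(F)F (silicon only in intermediate 5); N-bromosuccinimide, O=C1CCC(=O)N1Br
Why: Soft enolisation followed by electrophilic α-bromination of the silyl enol ether, which should react at −78 °C far faster than the alkoxy-substituted rings and so avoid nuclear bromination.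

Step 4
Reactants: 6 1-[2,4-bis(benzyloxy)-6-{[3,4-bis(benzyloxy)phenyl]methoxy}phenyl]-2-bromoethan-1-one; 7 3,4,5-tris(benzyloxy)benzoic acid
Product: 8 2-[2,4-bis(benzyloxy)-6-{[3,4-bis(benzyloxy)phenyl]methoxy}phenyl]-2-oxoethyl 3,4,5-tris(benzyloxy)benzoate
Conditions: K2CO3, DMF, rt
Reagents that add atoms: none
Why: SN2 displacement of the phenacyl bromide by the carboxylate (phenacyl ester formation) places the protected gallate on the future C3 oxygen.

Step 5
Reactants: 8 2-[2,4-bis(benzyloxy)-6-{[3,4-bis(benzyloxy)phenyl]methoxy}phenyl]-2-oxoethyl 3,4,5-tris(benzyloxy)benzoate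
Product: 10 (2R,3R)-5,7-bis(benzyloxy)-2-[3,4-bis(benzyloxy)phenyl]-4-oxo-3,4-dihydro-2H-chromen-3-yl 3,4,5-tris(benzyloxy)benzoate, via aryloxocarbenium ion 9 (not isolated)
Conditions: DDQ (1.2 equiv), TRIP [3,3'-bis(2,4,6-triisopropylphenyl)-1,1'-binaphthyl-2,2'-diyl hydrogen phosphate] (10 mol %, enantiomer giving the (2R) product), 4 Å MS, CH2Cl2, 0 °C to rt
Reagents that add atoms: none
Why: Proposed new method: DDQ abstracts hydride from the one C–H position that is both benzylic to the electron-rich 3,4-dialkoxyphenyl ring B and α to the ether oxygen O1, and proton transfer from the acid to the reduced quinone leaves aryloxocarbenium ion 9 paired with the chiral phosphate, which also hydrogen-bonds the acid-generated enol of the C4 ketone, so that the enol carbon C3 attacks C2 inside the ion pair. The closest known reaction types are the DDQ-mediated oxidative cyclisation of benzylic ethers onto tethered enol nucleophiles (dehydrogenative coupling of ethers with ketones) and chiral phosphoric acid catalysis of enol additions to oxidatively generated benzylic cations; the enantioselective intramolecular variant on an aryl benzyl ether is untested. Ring C closes in a 6-(enolendo)-endo-trig, aldol-type mode through a chair-like transition state. C2 is set by the phosphate, which shields one face of the planar cation (catalyst control), and C3 by the transition state with both substituents pseudo-equatorial and, because C3 is α to the ketone, by acid-catalysed equilibration to the trans isomer without touching C2. The step needs chemoselective oxidation at C2, secured because the seven other O–CH2 groups are benzylic only to unactivated phenyl rings, and C- rather than O-alkylation of the enol, secured because an O-alkylated cyclic enol acetal would re-ionise under the acid and funnel to the ketone. Over-oxidation to the flavonol should be avoided by the small excess of DDQ at or below room temperature.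

Step 6
Reactants: 10 (2R,3R)-5,7-bis(benzyloxy)-2-[3,4-bis(benzyloxy)phenyl]-4-oxo-3,4-dihydro-2H-chromen-3-yl 3,4,5-tris(benzyloxy)benzoate
Product: 11 (2R,3S,4S)-5,7-bis(benzyloxy)-2-[3,4-bis(benzyloxy)phenyl]-4-hydroxy-3,4-dihydro-2H-chromen-3-yl 3,4,5-tris(benzyloxy)benzoate
Conditions: LiBH(s-Bu)3 (1.3 equiv), THF, −78 °C; AcOH quench at −78 °C
Reagents that add atoms: none
Why: Diastereoselective ketone reduction under steric approach control: the bulky trialkylborohydride should attack equatorially, as with 2-substituted cyclohexanones, giving the axial C4 hydroxyl cis to the equatorial C3 ester (4S), and the cold acidic quench is meant to prevent galloyl migration to the new alkoxide.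

Step 7
Reactants: 11 (2R,3S,4S)-5,7-bis(benzyloxy)-2-[3,4-bis(benzyloxy)phenyl]-4-hydroxy-3,4-dihydro-2H-chromen-3-yl 3,4,5-tris(benzyloxy)benzoate
Product: 12 (2R,3S,4S)-2-(3,4-dihydroxyphenyl)-4,5,7-trihydroxy-3,4-dihydro-2H-chromen-3-yl 3,4,5-trihydroxybenzoate (CNP0265773.1)
Conditions: H2 (1 atm), Pd(OH)2/C, EtOAc/MeOH, rt, short reaction time
Reagents that add atoms: none
Why: Catalytic hydrogenolysis of the seven benzyl ethers under neutral conditions, in which the ester and the secondary C4 carbinol are expected to survive.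

**Compound list**

1 | 1-(2,4,6-trihydroxyphenyl)ethan-1-one (2',4',6'-trihydroxyacetophenone) | CC(=O)c1c(O)cc(O)cc1O | starting material
2 | 1-[2,4-bis(benzyloxy)-6-hydroxyphenyl]ethan-1-one | CC(=O)c1c(O)cc(OCc2ccccc2)cc1OCc1ccccc1 | intermediate
3 | 3,4-bis(benzyloxy)benzyl chloride | ClCc1ccc(OCc2ccccc2)c(OCc2ccccc2)c1 | starting material
4 | 1-[2,4-bis(benzyloxy)-6-{[3,4-bis(benzyloxy)phenyl]methoxy}phenyl]ethan-1-one | CC(=O)c1c(OCc2ccc(OCc3ccccc3)c(OCc3ccccc3)c2)cc(OCc2ccccc2)cc1OCc1ccccc1 | intermediate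
5 | trimethylsilyl enol ether of 4 | C=C(O[Si](C)(C)C)c1c(OCc2ccc(OCc3ccccc3)c(OCc3ccccc3)c2)cc(OCc2ccccc2)cc1OCc1ccccc1 | intermediate (not isolated)
6 | 1-[2,4-bis(benzyloxy)-6-{[3,4-bis(benzyloxy)phenyl]methoxy}phenyl]-2-bromoethan-1-one | O=C(CBr)c1c(OCc2ccc(OCc3ccccc3)c(OCc3ccccc3)c2)cc(OCc2ccccc2)cc1OCc1ccccc1 | intermediate
7 | 3,4,5-tris(benzyloxy)benzoic acid | OC(=O)c1cc(OCc2ccccc2)c(OCc2ccccc2)c(OCc2ccccc2)c1 | starting material
8 | 2-[2,4-bis(benzyloxy)-6-{[3,4-bis(benzyloxy)phenyl]methoxy}phenyl]-2-oxoethyl 3,4,5-tris(benzyloxy)benzoate | O=C(OCC(=O)c1c(OCc2ccc(OCc3ccccc3)c(OCc3ccccc3)c2)cc(OCc2ccccc2)cc1OCc1ccccc1)c1cc(OCc2ccccc2)c(OCc2ccccc2)c(OCc2ccccc2)c1 | intermediate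
9 | aryloxocarbenium ion formed from 8 by loss of hydride at C2 | O=C(OCC(=O)c1c([O+]=Cc2ccc(OCc3ccccc3)c(OCc3ccccc3)c2)cc(OCc2ccccc2)cc1OCc1ccccc1)c1cc(OCc2ccccc2)c(OCc2ccccc2)c(OCc2ccccc2)c1 | intermediate (not isolated)
10 | (2R,3R)-5,7-bis(benzyloxy)-2-[3,4-bis(benzyloxy)phenyl]-4-oxo-3,4-dihydro-2H-chromen-3-yl 3,4,5-tris(benzyloxy)benzoate (2,3-trans) | O=C(O[C@@H]1[C@@H](c2ccc(OCc3ccccc3)c(OCc3ccccc3)c2)Oc2cc(OCc3ccccc3)cc(OCc3ccccc3)c2C1=O)c1cc(OCc2ccccc2)c(OCc2ccccc2)c(OCc2ccccc2)c1 | intermediate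
11 | (2R,3S,4S)-5,7-bis(benzyloxy)-2-[3,4-bis(benzyloxy)phenyl]-4-hydroxy-3,4-dihydro-2H-chromen-3-yl 3,4,5-tris(benzyloxy)benzoate (2,3-trans, 3,4-cis) | O=C(O[C@@H]1[C@@H](c2ccc(OCc3ccccc3)c(OCc3ccccc3)c2)Oc2cc(OCc3ccccc3)cc(OCc3ccccc3)c2[C@@H]1O)c1cc(OCc2ccccc2)c(OCc2ccccc2)c(OCc2ccccc2)c1 | intermediate
12 | (2R,3S,4S)-2-(3,4-dihydroxyphenyl)-4,5,7-trihydroxy-3,4-dihydro-2H-chromen-3-yl 3,4,5-trihydroxybenzoate | O=C(O[C@@H]1[C@@H](c2ccc(O)c(O)c2)Oc2cc(O)cc(O)c2[C@@H]1O)c1cc(O)c(O)c(O)c1 | target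

**Step count and risks**

Total step count: 7. Longest linear sequence: 7 steps (1 → 2 → 4 → 6 → 8 → 10 → 11 → 12).

Steps most likely to fail:

Step 5 (Proposed new method). Facial discrimination in the ion pair may be weak because part of the cation reacts while still paired with the achiral reduced-quinone anion; traces of water may also intercept the cation and cleave the ring-B benzyl ether. Fallback (known chemistry), from 8 back to 10: the cyclisation is run in its racemic form (DDQ, diphenyl phosphate, 4 Å MS, CH2Cl2; dehydrogenative coupling of a benzylic ether with a ketone), which should give 10 together with its (2S,3S) enantiomer F1. The racemate is then resolved kinetically by transfer hydrogenation with RuCl(p-cymene)[(R,R)-TsDPEN] in HCO2H/Et3N. This catalyst fixes the sense of hydride delivery at C4; in F1 that sense is anti to the 2-aryl group, the mode preferred in kinetic resolutions of flavanones, so F1 should be reduced to the (2S,3R,4S) alcohol F2. In 10 catalyst and substrate preferences are opposed, so 10 should remain and is separated by chromatography, which returns to the route at 10.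

Step 6. Hydride may be delivered from the wrong face (3,4-trans alcohol), or the galloyl group may migrate to the cis C4 alkoxide before the quench.

Step 7. Once ring A is unmasked, the doubly activated benzylic C4–O bond may be cleaved hydrogenolytically, or C4 may ionise and the product oligomerise. Fallback, from 10 to 12, avoiding any hydrogenolysis in the presence of the carbinol: 10 is debenzylated (H2, Pd/C, THF/MeOH) to F3 and persilylated (TBSCl, imidazole, DMAP, DMF) to the hepta-O-tert-butyldimethylsilyl ketone F4. F4 is reduced with LiBH(s-Bu)3 (THF, −78 °C) to the silylated 3,4-cis alcohol F5, and the silyl ethers are removed with buffered fluoride (Et3N·3HF, THF, 0 °C) to give 12.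

Further compounds
F1 | step 5 | (2S,3S)-5,7-bis(benzyloxy)-2-[3,4-bis(benzyloxy)phenyl]-4-oxo-3,4-dihydro-2H-chromen-3-yl 3,4,5-tris(benzyloxy)benzoate (enantiomer of 10) | O=C(O[C@H]1[C@H](c2ccc(OCc3ccccc3)c(OCc3ccccc3)c2)Oc2cc(OCc3ccccc3)cc(OCc3ccccc3)c2C1=O)c1cc(OCc2ccccc2)c(OCc2ccccc2)c(OCc2ccccc2)c1
F2 | step 5 | (2S,3R,4S)-5,7-bis(benzyloxy)-2-[3,4-bis(benzyloxy)phenyl]-4-hydroxy-3,4-dihydro-2H-chromen-3-yl 3,4,5-tris(benzyloxy)benzoate | O=C(O[C@H]1[C@H](c2ccc(OCc3ccccc3)c(OCc3ccccc3)c2)Oc2cc(OCc3ccccc3)cc(OCc3ccccc3)c2[C@@H]1O)c1cc(OCc2ccccc2)c(OCc2ccccc2)c(OCc2ccccc2)c1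
F3 | step 7 | (2R,3R)-2-(3,4-dihydroxyphenyl)-5,7-dihydroxy-4-oxo-3,4-dihydro-2H-chromen-3-yl 3,4,5-trihydroxybenzoate | O=C(O[C@@H]1[C@@H](c2ccc(O)c(O)c2)Oc2cc(O)cc(O)c2C1=O)c1cc(O)c(O)c(O)c1
F4 | step 7 | (2R,3R)-5,7-bis[(tert-butyldimethylsilyl)oxy]-2-{3,4-bis[(tert-butyldimethylsilyl)oxy]phenyl}-4-oxo-3,4-dihydro-2H-chromen-3-yl 3,4,5-tris[(tert-butyldimethylsilyl)oxy]benzoate | O=C(O[C@@H]1[C@@H](c2ccc(O[Si](C)(C)C(C)(C)C)c(O[Si](C)(C)C(C)(C)C)c2)Oc2cc(O[Si](C)(C)C(C)(C)C)cc(O[Si](C)(C)C(C)(C)C)c2C1=O)c1cc(O[Si](C)(C)C(C)(C)C)c(O[Si](C)(C)C(C)(C)C)c(O[Si](C)(C)C(C)(C)C)c1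
F5 | step 7 | (2R,3S,4S)-5,7-bis[(tert-butyldimethylsilyl)oxy]-2-{3,4-bis[(tert-butyldimethylsilyl)oxy]phenyl}-4-hydroxy-3,4-dihydro-2H-chromen-3-yl 3,4,5-tris[(tert-butyldimethylsilyl)oxy]benzoate | O=C(O[C@@H]1[C@@H](c2ccc(O[Si](C)(C)C(C)(C)C)c(O[Si](C)(C)C(C)(C)C)c2)Oc2cc(O[Si](C)(C)C(C)(C)C)cc(O[Si](C)(C)C(C)(C)C)c2[C@@H]1O)c1cc(O[Si](C)(C)C(C)(C)C)c(O[Si](C)(C)C(C)(C)C)c(O[Si](C)(C)C(C)(C)C)c1
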